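Ring B holds a C6 ketone with the exocyclic C8=C17 methylene β,γ to it. This array is the C7-protonated form of a C6(OSi)=C7–C8=C17 dienol ether, the adduct of a 2-silyloxy vinylallene (C5=C6–C7=C8=C17) and a C9=C10 alkene. The plan rests on cutting C5–C10 and C8–C9. One intramolecular Diels–Alder reaction closes rings A and B together, sets C5, C9 and C10, and leaves the methylene and the masked ketone in place. Its precursor is acyclic: a Z-silyl enol ether carrying a terminal allene at one end, an E-β-methyl enoate at the other, linked by C1–C4 with the gem-dimethyl group and the syn-2,3-dichloride.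

Key step: step 12

Assumption: labdane numbering (C1–C20) is used for every intermediate. The antipode of the Schiff-base ligand in step 3 is picked so that the (2R,3R)-dichloride forms; the sense of induction is inferred from simpler Z-allylic alcohols, and both ligand antipodes are accessible.

Step 1
Reactants: 1 2,2-dimethylpent-4-enal
Product: 2 methyl (2Z)-4,4-dimethylhepta-2,6-dienoate
Conditions: (CF3CH2O)2P(O)CH2CO2Me, KN(SiMe3)2, 18-crown-6, THF, −78 °C
Reagents that add atoms: methyl bis(2,2,2-trifluoroethyl)phosphonoacetate, COC(=O)CP(=O)(OCC(F)(F)F)OCC(F)(F)F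
Why: Still–Gennari olefination, in which the kinetically formed adduct of the electron-poor phosphonate collapses fast and irreversibly, should give the Z-enoate even from this α-quaternary, non-enolisable aldehyde, and it brings in C1 and C2.

Step 2
Reactants: 2 methyl (2Z)-4,4-dimethylhepta-2,6-dienoate
Product: 3 (2Z)-4,4-dimethylhepta-2,6-dien-1-ol
Conditions: iBu2AlH (2.5 equiv), CH2Cl2, −78 → 0 °C; aq. potassium sodium tartrate
Reagents that add atoms: none
Why: 1,2-Reduction of an enoate with iBu2AlH gives the allylic alcohol without touching either alkene or the Z geometry.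

Step 3
Reactants: 3 (2Z)-4,4-dimethylhepta-2,6-dien-1-ol
Product: 4 (2R,3R)-2,3-dichloro-4,4-dimethylhept-6-en-1-ol
Conditions: ClTi(OiPr)3 (1.1 equiv), tBuOCl (1.1 equiv), chiral tridentate salicylaldimine–amino alcohol (O,N,O) Schiff-base ligand (20 mol %), hexanes, −20 °C
Reagents that add atoms: tert-butyl hypochlorite, CC(C)(C)OCl; chlorotitanium triisopropoxide, CC(C)O[Ti](Cl)(OC(C)C)OC(C)C
Why: In this titanium-templated catalytic enantioselective dichlorination of an allylic alcohol, the alkoxide of 3 binds the ligand-bearing titanium centre, so electrophilic chlorine from tBuOCl and titanium-bound chloride add anti across the bound Z-alkene only, which sets C2 and C3 as the syn (2R,3R)-dichloride and leaves the remote allyl group alone.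

Step 4
Reactants: 4 (2R,3R)-2,3-dichloro-4,4-dimethylhept-6-en-1-ol
Product: 5 (2R,3R)-2,3-dichloro-4,4-dimethylhept-6-en-1-yl trifluoromethanesulfonate
Conditions: Tf2O, 2,6-lutidine, CH2Cl2, −78 °C; cold aqueous wash, used at once
Reagents that add atoms: trifluoromethanesulfonic anhydride, O=S(=O)(OS(=O)(=O)C(F)(F)F)C(F)(F)F
Why: O-Sulfonylation of the primary alcohol with a weak, hindered pyridine base is fast at −78 °C and does not close the chlorohydrin to an epoxide.

Step 5
Reactants: 5 (2R,3R)-2,3-dichloro-4,4-dimethylhept-6-en-1-yl trifluoromethanesulfonate; 6 ethynyltrimethylsilane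
Product: 8 [(4R,5R)-4,5-dichloro-6,6-dimethylnon-8-en-1-yn-1-yl]trimethylsilane, via lithium trimethylsilylacetylide 7 (not isolated)
Conditions: 6, n-BuLi, THF, −78 °C; then 5, DMPU, −78 → −30 °C
Reagents that add atoms: none
Why: SN2 alkylation of a lithium acetylide by a primary triflate forms C1–C10, and the very good leaving group lets substitution run at a temperature where E2 loss of HOTf or HCl is slow, so C2 and C3 stay untouched.

Step 6
Reactants: 8 [(4R,5R)-4,5-dichloro-6,6-dimethylnon-8-en-1-yn-1-yl]trimethylsilane
Product: 9 (4R,5R)-4,5-dichloro-6,6-dimethylnon-8-en-1-yne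
Conditions: K2CO3 (0.2 equiv), MeOH, 0 °C
Reagents that add atoms: none
Why: Carbonate-catalysed methanolysis of the alkynyl C–Si bond is mild and cold enough that the homopropargylic C2 chloride is not eliminated.

Step 7
Reactants: 9 (4R,5R)-4,5-dichloro-6,6-dimethylnon-8-en-1-yne
Product: 11 methyl (2E,5R,6R)-5,6-dichloro-3,7,7-trimethyldeca-2,9-dienoate, via E-alkenyldimethylalane 10 (not isolated)
Conditions: AlMe3 (2.5 equiv), Cp2ZrCl2 (0.2 equiv), CH2Cl2, 0 °C → rt; then ClCO2Me, 0 °C → rt
Reagents that add atoms: trimethylaluminium, C[Al](C)C; methyl chloroformate, COC(=O)Cl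
Why: Negishi zirconium-catalysed carboalumination adds CH3 (C20) and aluminium syn across the terminal alkyne, with methyl on the internal carbon and much faster than across the monosubstituted alkene, and acylation of the alkenylalane by the chloroformate with retention gives the E-enoate (C1 trans to C11).

Step 8
Reactants: 11 methyl (2E,5R,6R)-5,6-dichloro-3,7,7-trimethyldeca-2,9-dienoate
Product: 12 methyl (2E,5R,6R)-5,6-dichloro-3,7,7-trimethyl-9-oxonon-2-enoate
Conditions: OsO4 (2 mol %), NaIO4 (4 equiv), 2,6-lutidine, dioxane–H2O, rt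
Reagents that add atoms: sodium periodate, [Na+].[O-]I(=O)(=O)=O (terminal oxygen source); osmium tetroxide, O=[Os](=O)(=O)=O (oxygen relay)
Why: In the Lemieux–Johnson cleavage OsO4 dihydroxylates the electron-rich monosubstituted alkene in preference to the trisubstituted, electron-poor enoate, and periodate cuts the diol to the C6 aldehyde while 2,6-lutidine suppresses over-oxidation.

Step 9
Reactants: 12 methyl (2E,5R,6R)-5,6-dichloro-3,7,7-trimethyl-9-oxonon-2-enoate; 13 propargyl bromide
Product: 15 methyl (2E,5R,6R)-5,6-dichloro-9-hydroxy-3,7,7-trimethyldodec-2-en-11-ynoate (epimeric at the carbinol carbon), via allenylzinc bromide 14 (not isolated)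
Conditions: 13, Zn dust, THF, 0 °C; solution decanted from excess Zn; then 12, THF, −78 → 0 °C; aq. NH4Cl
Reagents that add atoms: none
Why: Addition of an allenylzinc halide to an aldehyde through a cyclic SE2′ transition state gives the homopropargylic alcohol (C7, C8, C17) and tolerates the ester; because the reagent is made beforehand and separated from the metal, the vicinal dichloride never meets reducing zinc, and the carbinol configuration is irrelevant since it is erased in step 10.

Step 10
Reactants: 15 methyl (2E,5R,6R)-5,6-dichloro-9-hydroxy-3,7,7-trimethyldodec-2-en-11-ynoate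
Product: 17 methyl (2E,5R,6R)-5,6-dichloro-3,7,7-trimethyl-9-oxododeca-2,10,11-trienoate, via beta-gamma-ynone 16 (not isolated)
Conditions: Dess–Martin periodinane, CH2Cl2, 0 °C → rt; aq. Na2S2O3/NaHCO3 wash; then Et3N (0.2 equiv), CH2Cl2, 0 °C
Reagents that add atoms: none
Why: Dess–Martin oxidation is followed by an amine-catalysed prototropic shift, in which Et3N removes a proton from the doubly activated C7 methylene of the ynone and reprotonation at C17 moves the system into the more stable conjugated allenyl ketone.

Step 11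
Reactants: 17 methyl (2E,5R,6R)-5,6-dichloro-3,7,7-trimethyl-9-oxododeca-2,10,11-trienoate
Product: 18 methyl (2E,5R,6R,8Z)-9-(tert-butyldimethylsilyloxy)-5,6-dichloro-3,7,7-trimethyldodeca-2,8,10,11-tetraenoate
Conditions: TBSOTf (1.3 equiv), iPr2NEt (2 equiv), CH2Cl2, −78 → −30 °C; cold aq. NaHCO3; Et3N-deactivated silica
Reagents that add atoms: tert-butyldimethylsilyl triflate, CC(C)(C)[Si](C)(C)OS(=O)(=O)C(F)(F)F
Why: Soft enolisation (O-silylation, then amine deprotonation) of an enone-type ketone goes kinetically to the cross-conjugated α′ side, here C5, and never forms a free enolate that could displace the γ-chloride at C3, while allylic strain between quaternary C4 and the allenyl group leaves the Z enol ether (C4 cis to OSi) as the accessible geometry.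

Step 12
Reactants: 18 methyl (2E,5R,6R,8Z)-9-(tert-butyldimethylsilyloxy)-5,6-dichloro-3,7,7-trimethyldodeca-2,8,10,11-tetraenoate
Product: 19 bicyclic dienol ether ester: trans-decalin with 2α-Cl/3β-Cl/4,4-Me2/5α-H/10β-Me/9β-CO2Me (9α-H)/C6(OTBS)=C7/C8=C17
Conditions: toluene (0.01 M, degassed), BHT (0.1 equiv), base-washed sealed tube, 110 °C
Reagents that add atoms: none
Why: This is a thermal, concerted but asynchronous [4+2] cycloaddition (type 1 intramolecular Diels–Alder reaction of a 1,7,9-decatriene): the enol ether carbon C5, which carries the largest diene HOMO coefficient, bonds ahead to the enoate β-carbon C10 while the central allene carbon C8 closes on C9, so tether and electronic (para) preference agree. The closest known reactions are intramolecular Diels–Alder reactions of vinylallenes and of 2-silyloxy dienes bearing tethered enoates, and intermolecular cycloadditions of siloxy vinylallenes. Ring A (C1–C5 plus C10) closes as the tether ring through the C5–C10 bond in a chair-like array, and ring B (C5–C10) is the new cyclohexene made by both new bonds, its C6=C7 bond and the untouched C8=C17 bond forming a dienol ether that is locked s-trans and cannot cycloadd again. C9 and C10 are tied to each other by suprafacial addition to the E-enoate (C20 and CO2Me cis, both β); C5 follows from the Z enol ether (C4 outside) combined with the ester-endo, tether-exo arrangement, which gives the trans fusion and puts the smallest C10 substituent (CH3) axial; all three are tied to C2 and C3 because only one diene face lets the chair tether keep both C–Cl bonds equatorial, the other face forcing C2–Cl into 1,3-diaxial contact with C20 and a C4 methyl group. The step thus needs trans over cis fusion and one π-face out of two, and both rest on features already in the substrate: the two alkene geometries, quaternary C4 and the syn dichloride. Reactivity is helped by the gem-dimethyl effect and by the absence of an inside substituent at C8, C4 has no hydrogen for a competing 1,5-hydrogen shift, and BHT, dilution and base-washed glass hold back allene oligomerisation and enol ether hydrolysis.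

Step 13
Reactants: 19 bicyclic dienol ether ester
Product: 20 bicyclic dienol ether alcohol: as 19 but 9β-CH2OH
Conditions: iBu2AlH (2.5 equiv), CH2Cl2, −78 → −20 °C; aq. potassium sodium tartrate
Reagents that add atoms: none
Why: In this ester-to-alcohol reduction with iBu2AlH the silyl dienol ether masks the C6 carbonyl group, and neither it nor the secondary chlorides react with the hydride in the cold.

Step 14
Reactants: 20 bicyclic dienol ether alcohol
Product: 21 bicyclic dienol ether aldehyde: as 19 but 9β-CHO
Conditions: Dess–Martin periodinane, pyridine, CH2Cl2, 0 °C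
Reagents that add atoms: none
Why: Dess–Martin oxidation buffered with pyridine is neither acidic enough to protonate the dienol ether nor basic enough to move the C9 hydrogen, which is both α to the new aldehyde and allylic.

Step 15
Reactants: 21 bicyclic dienol ether aldehyde
Product: 22 bis(enol ether): as 19 but 9β-CH=CHOMe (E/Z mixture)
Conditions: MeOCH2PPh3Cl (1.5 equiv), KN(SiMe3)2 (1.4 equiv), THF, 0 °C; then 21, −78 → 0 °C
Reagents that add atoms: (methoxymethyl)triphenylphosphonium chloride, COC[P+](c1ccccc1)(c1ccccc1)c1ccccc1.[Cl-]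
Why: Wittig methoxymethylenation adds C12, the ylide being made with a slight deficit of base and meeting the aldehyde at −78 °C so that addition outruns deprotonation at C9, and the alkene geometry is of no consequence.

Step 16
Reactants: 22 bis(enol ether)
Product: 24 keto aldehyde: trans-decalin with 2α-Cl/3β-Cl/4,4-Me2/5α-H/10β-Me/C6=O/C7H2/C8=C17/9β-CH2CHO, via C6-keto methyl enol ether 23 (not isolated)
Conditions: Bu4NF (1.1 equiv), AcOH (1.6 equiv), THF, −40 → 0 °C; then 0.5 M aq. HCl, THF, 0 °C
Reagents that add atoms: water, O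
Why: Fluoride cleaves the O–Si bond to the extended dienolate, which acetic acid protonates kinetically at the α-carbon C7 (deconjugative protonation) and not at C17, where direct acid hydrolysis of the dienol ether would risk attack, and the remaining methyl enol ether then hydrolyses in dilute acid far faster than the β,γ-enone can enolise.

Step 17
Reactants: 25 methyl 4-chloro-4-oxobutanoate; 26 (R)-4-benzylthiazolidine-2-thione
Product: 27 methyl 4-[(4R)-4-benzyl-2-thioxo-1,3-thiazolidin-3-yl]-4-oxobutanoate
Conditions: Et3N, DMAP (cat.), CH2Cl2, 0 °C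
Reagents that add atoms: none
Why: N-Acylation of the thiazolidinethione by the acid chloride under DMAP catalysis is selective because the methyl ester end is far less electrophilic.

Step 18
Reactants: 24 keto aldehyde; 27 methyl 4-[(4R)-4-benzyl-2-thioxo-1,3-thiazolidin-3-yl]-4-oxobutanoate
Product: 29 (12S,13R)-syn aldol adduct: 24 extended at C12 by CH(OH)–CH(CH2CO2Me)–C(=O)–N-[(R)-4-benzyl-2-thioxothiazolidin-3-yl], via chlorotitanium Z-enolate 28 (not isolated)
Conditions: 27 (1.5 equiv), TiCl4, iPr2NEt, N-methylpyrrolidinone, CH2Cl2, 0 °C; then 24, −78 → −20 °C; aq. NH4Cl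
Reagents that add atoms: none
Why: In the titanium-mediated thiazolidinethione aldol addition under the amine/N-methylpyrrolidinone protocol, the chlorotitanium Z-enolate reacts through a non-chelated chair transition state on the face away from the benzyl group, which gives the Evans-syn (12S,13R) adduct from the (R)-auxiliary, and the aldehyde reacts far faster than the hindered C6 ketone.

Step 19
Reactants: 29 (12S,13R)-syn aldol adduct
Product: 31 haterumaimide B, via primary amide 30 (not isolated)
Conditions: NH3 (0.5 M in dioxane, 5 equiv), THF, 0 °C; then MeOH, 0 °C → rt until 30 is consumed; AcOH quench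
Reagents that add atoms: ammonia, N
Why: Aminolysis of the activated N-acyl thiazolidinethione by NH3 is followed by 5-exo-trig attack of the primary amide on the C15 methyl ester (imide formation), for which ammonia in methanol is base enough, so C13, the retro-aldol-prone C12–C13 bond and the β,γ-enone meet nothing stronger, and any γ-lactone formed from C12–OH and C15 is drawn to the same imide.

Compound list
1 | 2,2-dimethylpent-4-enal | C=CCC(C)(C)C=O | starting material
2 | methyl (2Z)-4,4-dimethylhepta-2,6-dienoate | C=CCC(C)(C)/C=C\C(=O)OC | intermediate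
3 | (2Z)-4,4-dimethylhepta-2,6-dien-1-ol | C=CCC(C)(C)/C=C\CO | intermediate
4 | (2R,3R)-2,3-dichloro-4,4-dimethylhept-6-en-1-ol | C=CCC(C)(C)[C@@H](Cl)[C@H](Cl)CO | intermediate
5 | (2R,3R)-2,3-dichloro-4,4-dimethylhept-6-en-1-yl triflate | C=CCC(C)(C)[C@@H](Cl)[C@H](Cl)COS(=O)(=O)C(F)(F)F | intermediate
6 | ethynyltrimethylsilane | C#C[Si](C)(C)C | starting material
7 | lithium trimethylsilylacetylide (not isolated) | [Li]C#C[Si](C)(C)C | intermediate
8 | [(4R,5R)-4,5-dichloro-6,6-dimethylnon-8-en-1-yn-1-yl]trimethylsilane | C=CCC(C)(C)[C@@H](Cl)[C@H](Cl)CC#C[Si](C)(C)C | intermediate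
9 | (4R,5R)-4,5-dichloro-6,6-dimethylnon-8-en-1-yne | C=CCC(C)(C)[C@@H](Cl)[C@H](Cl)CC#C | intermediate
10 | E-alkenyldimethylalane from syn methylalumination of 9 (not isolated) | C=CCC(C)(C)[C@@H](Cl)[C@H](Cl)C/C(C)=C/[Al](C)C | intermediate
11 | methyl (2E,5R,6R)-5,6-dichloro-3,7,7-trimethyldeca-2,9-dienoate | C=CCC(C)(C)[C@@H](Cl)[C@H](Cl)C/C(C)=C/C(=O)OC | intermediate
12 | methyl (2E,5R,6R)-5,6-dichloro-3,7,7-trimethyl-9-oxonon-2-enoate | O=CCC(C)(C)[C@@H](Cl)[C@H](Cl)C/C(C)=C/C(=O)OC | intermediate
13 | propargyl bromide | C#CCBr | starting material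
14 | allenylzinc bromide (not isolated) | C=C=C[Zn]Br | intermediate
15 | methyl (2E,5R,6R)-5,6-dichloro-9-hydroxy-3,7,7-trimethyldodec-2-en-11-ynoate, carbinol epimers | C#CCC(O)CC(C)(C)[C@@H](Cl)[C@H](Cl)C/C(C)=C/C(=O)OC | intermediate
16 | β,γ-ynone, methyl (2E,5R,6R)-5,6-dichloro-3,7,7-trimethyl-9-oxododec-2-en-11-ynoate (not isolated) | C#CCC(=O)CC(C)(C)[C@@H](Cl)[C@H](Cl)C/C(C)=C/C(=O)OC | intermediate
17 | allenyl ketone, methyl (2E,5R,6R)-5,6-dichloro-3,7,7-trimethyl-9-oxododeca-2,10,11-trienoate | C=C=CC(=O)CC(C)(C)[C@@H](Cl)[C@H](Cl)C/C(C)=C/C(=O)OC | intermediate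
18 | 2-silyloxy vinylallene, methyl (2E,5R,6R,8Z)-9-(tert-butyldimethylsilyloxy)-5,6-dichloro-3,7,7-trimethyldodeca-2,8,10,11-tetraenoate | C=C=C/C(O[Si](C)(C)C(C)(C)C)=C/C(C)(C)[C@@H](Cl)[C@H](Cl)C/C(C)=C/C(=O)OC | intermediate
19 | trans-decalin silyl dienol ether ester (2α,3β-Cl2, 5α-H, 9α-H, 10β-Me, 9β-CO2Me, C6(OTBS)=C7, C8=C17) | C=C1C=C(O[Si](C)(C)C(C)(C)C)[C@H]2C(C)(C)[C@@H](Cl)[C@H](Cl)C[C@]2(C)[C@H]1C(=O)OC | intermediate
20 | as 19, 9β-CH2OH | C=C1C=C(O[Si](C)(C)C(C)(C)C)[C@H]2C(C)(C)[C@@H](Cl)[C@H](Cl)C[C@]2(C)[C@H]1CO | intermediate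
21 | as 19, 9β-CHO | C=C1C=C(O[Si](C)(C)C(C)(C)C)[C@H]2C(C)(C)[C@@H](Cl)[C@H](Cl)C[C@]2(C)[C@H]1C=O | intermediate
22 | as 19, 9β-CH=CHOMe (E/Z mixture) | C=C1C=C(O[Si](C)(C)C(C)(C)C)[C@H]2C(C)(C)[C@@H](Cl)[C@H](Cl)C[C@]2(C)[C@H]1C=COC | intermediate
23 | C6 ketone with C8=C17 methylene and 9β-CH=CHOMe (not isolated) | C=C1CC(=O)[C@H]2C(C)(C)[C@@H](Cl)[C@H](Cl)C[C@]2(C)[C@H]1C=COC | intermediate
24 | C6-keto C12-aldehyde (9β-CH2CHO) | C=C1CC(=O)[C@H]2C(C)(C)[C@@H](Cl)[C@H](Cl)C[C@]2(C)[C@H]1CC=O | intermediate
25 | methyl 4-chloro-4-oxobutanoate | COC(=O)CCC(Cl)=O | starting material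
26 | (R)-4-benzylthiazolidine-2-thione | S=C1N[C@H](Cc2ccccc2)CS1 | starting material
27 | methyl 4-[(4R)-4-benzyl-2-thioxo-1,3-thiazolidin-3-yl]-4-oxobutanoate | COC(=O)CCC(=O)N1[C@H](Cc2ccccc2)CSC1=S | intermediate
28 | chlorotitanium Z-enolate of 27 (not isolated) | COC(=O)C/C=C(\O[Ti](Cl)(Cl)Cl)N1[C@H](Cc2ccccc2)CSC1=S | intermediate
29 | (12S,13R)-syn aldol adduct | C=C1CC(=O)[C@H]2C(C)(C)[C@@H](Cl)[C@H](Cl)C[C@]2(C)[C@H]1C[C@H](O)[C@@H](CC(=O)OC)C(=O)N1[C@H](Cc2ccccc2)CSC1=S | intermediate
30 | (12S,13R)-C16 primary amide C15 methyl ester (not isolated) | C=C1CC(=O)[C@H]2C(C)(C)[C@@H](Cl)[C@H](Cl)C[C@]2(C)[C@H]1C[C@H](O)[C@@H](CC(=O)OC)C(N)=O | intermediate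
31 | haterumaimide B (2R,3R,5R,9S,10R,12S,13R) | C=C1CC(=O)[C@H]2C(C)(C)[C@@H](Cl)[C@H](Cl)C[C@]2(C)[C@H]1C[C@H](O)[C@H]1CC(=O)NC1=O | target

Total step count: 19. Longest linear sequence: 18 steps (steps 1–16, 18 and 19, from 2,2-dimethylpent-4-enal).

Steps most likely to fail

Step 12. The C5–C10 bond joins a neopentyl-type carbon to a fully substituted enoate carbon, so the cycloaddition may be too slow. Allene oligomerisation or erosion of the endo/exo preference could then take over. The fallback lowers the dienophile LUMO before ring formation instead of adjusting the oxidation state after it. Setting out from 18, iBu2AlH (CH2Cl2, −78 °C) would give the tetraenol F1, and MnO2 (CH2Cl2, rt) the tetraenal F2. The enal of F2 should cyclise at or below room temperature through the same chair, carbonyl-endo array, if necessary with Me2AlCl at −78 °C. The adduct is aldehyde 21, so the route is rejoined there and steps 13 and 14 are no longer needed.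

Step 11. The silylated ketone may lose a proton from the allene terminus C17 instead of from the hindered C5 methylene, or the amine may add to C8, so that regiocontrol of enolisation is lost. The fallback makes the allene last, from a ketone in which C5 is the only readily enolisable position. Setting out from aldehyde 12, Zn(OTf)2/Et3N-mediated addition of prop-2-yn-1-yl methyl carbonate would give the propargylic alcohol F3. Dess–Martin oxidation would give the conjugated ynone F4, and TBSOTf/iPr2NEt the Z-silyloxy enyne carbonate F5. Palladium-catalysed formate hydrogenolysis of the primary propargylic carbonate (Pd2(dba)3·CHCl3, PBu3, HCO2NH4, THF, rt) places hydrogen on C7 through an allenylpalladium hydride. This would unveil the terminal allene under neutral conditions and come back to the route at 18.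

Step 3. The tert-alkyl group at C4 shields C3, so face selection or the site at which chloride opens the chloronium ion may slip. The two opening modes lead to opposite enantiomers, so enantiomeric purity would erode. The fallback gives up asymmetric catalysis in favour of resolution. Setting out from 3, the same titanium-directed anti-dichlorination without the chiral ligand would give the racemic syn-dichloro alcohol F6 with unchanged chemoselectivity. Esterification with (S)-2-methoxy-2-phenylacetic acid (DCC, DMAP) and separation by chromatography or crystallisation would give the (2R,3R)-O-methylmandelate F7, and the (2S,3S)-O-methylmandelate F8 is set aside. Reductive cleavage of F7 with iBu2AlH at −78 °C (base is avoided because 4 is a chlorohydrin) comes back to the route at 4.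

Further compounds
F1 | step 12 | tetraenol, (2E,5R,6R,8Z)-9-(tert-butyldimethylsilyloxy)-5,6-dichloro-3,7,7-trimethyldodeca-2,8,10,11-tetraen-1-ol | C=C=C/C(O[Si](C)(C)C(C)(C)C)=C/C(C)(C)[C@@H](Cl)[C@H](Cl)C/C(C)=C/CO
F2 | step 12 | tetraenal, (2E,5R,6R,8Z)-9-(tert-butyldimethylsilyloxy)-5,6-dichloro-3,7,7-trimethyldodeca-2,8,10,11-tetraenal | C=C=C/C(O[Si](C)(C)C(C)(C)C)=C/C(C)(C)[C@@H](Cl)[C@H](Cl)C/C(C)=C/C=O
F3 | step 11 | propargylic alcohol, methyl (2E,5R,6R)-5,6-dichloro-9-hydroxy-12-[(methoxycarbonyl)oxy]-3,7,7-trimethyldodec-2-en-10-ynoate (carbinol epimers) | COC(=O)OCC#CC(O)CC(C)(C)[C@@H](Cl)[C@H](Cl)C/C(C)=C/C(=O)OC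
F4 | step 11 | conjugated ynone, methyl (2E,5R,6R)-5,6-dichloro-12-[(methoxycarbonyl)oxy]-3,7,7-trimethyl-9-oxododec-2-en-10-ynoate | COC(=O)OCC#CC(=O)CC(C)(C)[C@@H](Cl)[C@H](Cl)C/C(C)=C/C(=O)OC
F5 | step 11 | Z-silyloxy enyne carbonate, methyl (2E,5R,6R,8Z)-9-(tert-butyldimethylsilyloxy)-5,6-dichloro-12-[(methoxycarbonyl)oxy]-3,7,7-trimethyldodeca-2,8-dien-10-ynoate | COC(=O)OCC#C/C(O[Si](C)(C)C(C)(C)C)=C/C(C)(C)[C@@H](Cl)[C@H](Cl)C/C(C)=C/C(=O)OC
F6 | step 3 | racemic syn-dichloro alcohol, (2R*,3R*)-2,3-dichloro-4,4-dimethylhept-6-en-1-ol | C=CCC(C)(C)C(Cl)C(Cl)CO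
F7 | step 3 | (2R,3R)-O-methylmandelate, (2R,3R)-2,3-dichloro-4,4-dimethylhept-6-en-1-yl (S)-2-methoxy-2-phenylacetate | C=CCC(C)(C)[C@@H](Cl)[C@H](Cl)COC(=O)[C@@H](OC)c1ccccc1
F8 | step 3 | (2S,3S)-O-methylmandelate, (2S,3S)-2,3-dichloro-4,4-dimethylhept-6-en-1-yl (S)-2-methoxy-2-phenylacetate | C=CCC(C)(C)[C@H](Cl)[C@@H](Cl)COC(=O)[C@@H](OC)c1ccccc1
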